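## Analysis of the target

The target 17 is a 1,2-dihydronaphthalene. Ring A is the benzo ring (C4a to C8a) with a catechol at C6 and C7. Ring B is the carbocycle C1 to C4 with a C3=C4 double bond conjugated to ring A. Ring C is a 2-pyranone joined through its C4' to C1 and carrying a carboxylic acid at C6'. C2 and C3 each carry a further carboxylic acid.

There are two stereocentres, C1 (R) and C2 (S). They are adjacent and trans, so the pyranone and the C2 carboxyl lie on opposite faces of ring B. Both are labile. C1–H is benzylic to ring A and vinylogous to the lactone carbonyl through C4'=C3'. C2–H is α to a carboxyl and allylic to C3=C4. Loss of either proton opens the way to alkene migration and, with any oxidant, to the naphthalene, which erases both centres.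

The catechol is easily oxidised and the pyranone is an enol lactone that hydroxide or amines open, so the end game has to be acidic. The hard part is to form C1, which joins rings A and C, next to C2 with absolute control and without strong base.

The route uses the lability of C1. Because ring A and the pyranone carbonyl acidify C1–H, C1 can serve as the nucleophile that bonds to C2. Because C4a lies para to the C7 oxygen, it can capture an aldehyde carbon as C4.

## Retrosynthetic reasoning

**17 to 16 to 15.** The last operations only unmask polar groups. The ester C–O bonds at the C2 and C6' carboxyls and the two aryl O–CH3 bonds are cut, leading through catechol 16 to the dimethyl ether diester 15. Methyl ethers and simple alkyl esters are chosen because all of them fall under Lewis or Brønsted acid. A basic deprotection would open ring C and deprotonate C1 and C2. The forward steps must remove four alkyl groups without touching C3=C4 or either stereocentre.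

**15 to 14 to 12.** The bond between C3 and its carboxyl carbon is cut. In 12, C3 is the β-carbon of a styrene whose α-carbon C4 is linked through C4a to the para methoxy group at C7. It is therefore the most nucleophilic carbon of the molecule. A one-carbon electrophile can enter there by Vilsmeier formylation (through iminium salt 13 to aldehyde 14), and a Pinnick oxidation then gives 15. The gain is that the four-carbon partner of the key step becomes a simple enal instead of a trisubstituted, triply activated alkene. The forward reaction has to prefer C3 over C5 and C8 of ring A.

**12 to 8 and 9.** This is the central disconnection. The C1–C2 and C4–C4a bonds are cut, so ring B falls into benzylpyranone 8, which already joins C1 to rings A and C, and enal 9, which supplies C2, C3, C4 and the C2 ester. These two bonds are chosen because each end has the polarity the target offers: C1 as a stabilised carbanion, C2 as the β-carbon of an enal, C4 as an aldehyde carbon and C4a as a para-activated arene carbon. Cutting C1–C8a or C1–C4' would require arylation at a tertiary carbon, and cutting C2–C3 leaves no natural polarity. The gain is that ring B and both stereocentres arise in one operation, C2 under catalyst control, and ring C arrives intact. In the forward direction the Michael adduct 10 must form enantioselectively, cyclise through carbinol 11 at the position para to a methoxy group, and dehydrate.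

**8 to 6 and 7.** The bond between the benzylic carbon (the future C1) and the ring A carbon (the future C8a) is cut. This gives an sp3–sp2 cross-coupling between bromide 6 and boronic acid 7. Ring A then comes from a purchased building block with the correct 3,4-dioxygenation. The coupling must spare the lactone and the ester.

**6 to 5 to 4 to 1 and 2.** Bromide 6 comes from the C4' methyl group of 5 by radical substitution, and ester 5 from acid 4. Ring C is cut at the lactone C–O bond and at C5'–C6'. That is a vinylogous Claisen condensation of the γ-carbon of enoate 1 with oxalate 2, through dienolate 3, followed by lactonisation. All ring C carbons and the C6' carboxyl thus come from two bulk chemicals.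

## Alternatives that were turned down

**Alternative 1:** Ring B is opened at C1–C2 after a formal exchange of that bond for an O–C4 bond. The carbocycle is traced back to a benzo-fused six-membered lactone whose oxygen-bearing benzylic carbon (the later C4) carries the C2/C3 unit as an alkenyl diester. Forward, the silyl ketene acetal of this lactone undergoes an Ireland–Claisen [3,3] shift. C1–C2 forms, O–C4 breaks, the double bond moves to C3=C4 and the acid A1 results.
- For: the pericyclic step is well established. Ring B, the alkene and the C2 and C3 carboxyl carbons all appear at once. Here it is ahead of the chosen route, which spends steps 6 and 7 on the C3 carboxyl. Chirality would be transferred from one carbinol centre.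
- Against: the lactone tether forces a boat transition state, so A1 is the cis isomer and one centre must be inverted later. The enolisation needs a strong amide base next to a Michael acceptor. Above all, C1 carries only a carboxyl group. All of ring C (five more carbons and the C6' carboxyl) would have to be built from it through carbonyl intermediates in which C1–H is α to a carbonyl, benzylic and one elimination away from a naphthalene.
- Comparison: the chosen route brings ring C in as part of 8 and needs nine steps in all.

**Alternative 2:** Three bonds of ring B are cut: C1–C8a, C4–C4a and C3=C4. This leads to a symmetrical dimethoxy-substituted aryne and an open-chain formyl ester that carries the C2 ester and a phosphonate terminus. Forward, the formyl ester enolate adds to the aryne, the formyl group shifts to the neighbouring aryne carbon, and an intramolecular Horner–Wadsworth–Emmons olefination closes ring B to A2 in one flask.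
- For: three bonds form in one step. A symmetrical aryne raises no regiochemical question on ring A. The three carboxyl groups arrive differentiated. In carboxyl economy it is stronger than the chosen route, and in bonds per key step it is comparable.
- Against: nothing in the cascade controls absolute configuration. C1 is generated as a planar, ester-stabilised carbanion. C2, the only centre that could be carried in, is α to an ester and β to a formyl ester and would not survive the basic medium. The chain also holds two competing carbon acids. As in alternative 1, the C1 ester of A2 still has to be turned into ring C.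
- Comparison: the chosen route offers catalyst control of C2 and a preformed ring C.

**Alternative 3:** Only C2–C3 is cut. The precursor is an open-chain ester in which C1 already joins ring A and a second aryl group, and ring A carries a bromoalkenyl ester arm. The second aryl group is a dibenzyl-protected catechol, not ring C. Forward, zerovalent palladium inserts into the C3–Br bond, the C2 ester enolate replaces bromide on divalent palladium, and reductive elimination closes ring B to A3.
- For: enolate alkenylation is established chemistry. The diaryl-substituted C1 could be set beforehand by asymmetric conjugate arylation, which is a more secure source of absolute configuration than the new Michael step of the chosen route. The C3 ester is in place. The plan follows the probable biogenesis, in which ring C derives from a second catechol ring.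
- Against: ring C must be made at the very end by oxidative cleavage of the debenzylated catechol beside its oxygenated carbons, followed by relactonisation. The usual chemical cleavage occurs between the two oxygenated carbons and gives a diene diacid that lacks the enol oxygen of the lactone. The oxidant would also meet an oxidisable dihydronaphthalene. In addition, the enolate has to be formed with strong base beside a bromoalkenyl ester that can eliminate or accept nucleophiles.
- Comparison: the chosen route places its uncertain step at step 5 on simple material and needs no arene oxidation.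

Key step: step 5

## Route

Remark: all intermediates keep the locants of the target (C1 to C8a for the dihydronaphthalene, primed locants for the pyranone). The descriptor at C2 is R in 12 and S from 13 on, and C1 of 12 corresponds to 3S in open-chain 10. These are changes of CIP priority, not of geometry.

Step 1
Reactants: 1 methyl 3-methylbut-2-enoate; 2 dimethyl oxalate
Product: 4 4-methyl-2-oxo-2H-pyran-6-carboxylic acid, via potassium dienolate 3 (not isolated)
Conditions: KOMe, Et2O, 0 °C to rt; then conc. HCl, 90 °C
Reagents that add atoms: water, O
Why: Vinylogous Claisen condensation: methoxide removes a γ-proton of 1, the dienolate acylates at its γ-carbon with 2, and the product is held as the delocalised enolate 3. Acid then lets the enol oxygen close onto the enoate carbonyl (lactonisation with loss of methanol) and hydrolyses the remaining ester.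

Step 2
Reactants: 4 4-methyl-2-oxo-2H-pyran-6-carboxylic acid
Product: 5 methyl 4-methyl-2-oxo-2H-pyran-6-carboxylate
Conditions: MeOH, conc. H2SO4 (cat.), 65 °C
Reagents that add atoms: methanol, CO
Why: Fischer esterification. 2-Pyranone carboxylic acids are routinely esterified in acidic methanol, and the enol lactone is stable to acid.

Step 3
Reactants: 5 methyl 4-methyl-2-oxo-2H-pyran-6-carboxylate
Product: 6 methyl 4-(bromomethyl)-2-oxo-2H-pyran-6-carboxylate
Conditions: NBS, AIBN (cat.), PhCF3, 85 °C
Reagents that add atoms: N-bromosuccinimide, O=C1CCC(=O)N1Br
Why: Wohl–Ziegler bromination. The C4' methyl group holds the only allylic C–H bonds, and the electron-poor ring resists ionic bromination; the reaction is stopped short of full conversion to limit the dibromide.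

Step 4
Reactants: 6 methyl 4-(bromomethyl)-2-oxo-2H-pyran-6-carboxylate; 7 (3,4-dimethoxyphenyl)boronic acid
Product: 8 methyl 4-(3,4-dimethoxybenzyl)-2-oxo-2H-pyran-6-carboxylate
Conditions: PdCl2(dppf) (5 mol %) [dppf = 1,1'-bis(diphenylphosphino)ferrocene], K3PO4, toluene/H2O 20:1, 70 °C
Reagents that add atoms: none
Why: Suzuki–Miyaura coupling of an activated sp3 bromide. Zerovalent palladium inserts readily into the allylic-type C–Br bond, and reductive elimination at the CH2 terminus keeps the pyranone conjugated. Phosphate with little water should spare lactone and ester.

Step 5
Reactants: 8 methyl 4-(3,4-dimethoxybenzyl)-2-oxo-2H-pyran-6-carboxylate; 9 ethyl (E)-4-oxobut-2-enoate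
Product: 12 ethyl (1R,2R)-6,7-dimethoxy-1-[6-(methoxycarbonyl)-2-oxo-2H-pyran-4-yl]-1,2-dihydronaphthalene-2-carboxylate, via Michael adduct aldehyde 10 (not isolated), via benzylic carbinol 11 (not isolated)
Conditions: (S)-2-[diphenyl(trimethylsilyloxy)methyl]pyrrolidine (20 mol %), Et3N (50 mol %), CH2Cl2, 0 °C to rt; then CF3CO2H, CH2Cl2, 0 °C to rt; then Et3N (excess over the acid), rt
Reagents that add atoms: none
Why: Proposed new method: the closest known reaction types are iminium-catalysed Michael additions of nitroalkanes, malonates and vinylogous carbon acids to enals and the acid-mediated cyclodehydration of 4-arylbutanals to 1,2-dihydronaphthalenes; a 4-benzyl-2-pyranone has not been used as the donor. The (S)-prolinol ether condenses with 9 to an E-configured s-trans iminium ion with one face covered by the CPh2OSiMe3 group, while the tertiary amine reversibly removes the C1 proton of 8 (benzylic to ring A, vinylogous to the lactone carbonyl) to give a 2-oxido-4-benzylidene-4H-pyran. This soft dienolate adds through its exocyclic γ-carbon, which restores the pyranone, to the open Si face of the ester-bearing β-carbon and so sets C2 (R in 10 and 12); the iminium ion, not the ester, directs the attack β to the aldehyde. Hydrolysis of the enamine releases 10, whose C1 is not under catalyst control and is expected as an epimer mixture. Trifluoroacetic acid then protonates the aldehyde, C4a (para to the C7 methoxy group and less hindered than the carbon between the side chain and a methoxy group) attacks it in a 6-exo-trig Friedel–Crafts hydroxyalkylation that closes ring B, and carbinol 11 ionises to a C4 cation stabilised by the same methoxy group, which loses a C3 proton to give the C3=C4 styrene. Finally triethylamine, too weak to reach the less acidic C2–H (ester α and allylic only), should equilibrate the doubly activated C1–H towards the trans isomer 12, in which both substituents can stand pseudoaxial and anti. The step needs γ- over α-attack of the dienolate, β-to-aldehyde regiochemistry, face selectivity at C2 and para cyclisation; these rest on conjugation in the product, iminium activation, the catalyst shield and the methoxy pattern of ring A.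

Step 6
Reactants: 12 ethyl (1R,2R)-6,7-dimethoxy-1-[6-(methoxycarbonyl)-2-oxo-2H-pyran-4-yl]-1,2-dihydronaphthalene-2-carboxylate
Product: 14 ethyl (1R,2S)-3-formyl-6,7-dimethoxy-1-[6-(methoxycarbonyl)-2-oxo-2H-pyran-4-yl]-1,2-dihydronaphthalene-2-carboxylate, via vinylogous iminium chloride 13 (not isolated)
Conditions: POCl3, DMF, 0 to 60 °C; then aq. NaOAc, rt
Reagents that add atoms: N,N-dimethylformamide, CN(C)C=O; water, O
Why: Vilsmeier–Haack formylation of an electron-rich styrene. The chloroiminium ion attacks C3 because the resulting C4 cation is stabilised by the C7 methoxy group para to C4a, and loss of the C3 proton restores the alkene. The veratrole-type ring A is much less reactive, and the acidic medium leaves C1 and C2 untouched.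

Step 7
Reactants: 14 ethyl (1R,2S)-3-formyl-6,7-dimethoxy-1-[6-(methoxycarbonyl)-2-oxo-2H-pyran-4-yl]-1,2-dihydronaphthalene-2-carboxylate
Product: 15 (1R,2S)-2-(ethoxycarbonyl)-6,7-dimethoxy-1-[6-(methoxycarbonyl)-2-oxo-2H-pyran-4-yl]-1,2-dihydronaphthalene-3-carboxylic acid
Conditions: NaClO2, NaH2PO4, 2-methylbut-2-ene, t-BuOH/THF/H2O, 0 °C to rt
Reagents that add atoms: sodium chlorite, [Na+].[O-]Cl=O
Why: Pinnick oxidation, which converts conjugated aldehydes to acids without touching the alkene. The alkene scavenger removes hypochlorous acid before it can chlorinate ring A, and the buffered medium (about pH 4) is safe for the lactone and both stereocentres.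

Step 8
Reactants: 15 (1R,2S)-2-(ethoxycarbonyl)-6,7-dimethoxy-1-[6-(methoxycarbonyl)-2-oxo-2H-pyran-4-yl]-1,2-dihydronaphthalene-3-carboxylic acid
Product: 16 (1R,2S)-2-(ethoxycarbonyl)-6,7-dihydroxy-1-[6-(methoxycarbonyl)-2-oxo-2H-pyran-4-yl]-1,2-dihydronaphthalene-3-carboxylic acid
Conditions: BBr3 (excess), CH2Cl2, −78 to 0 °C; then H2O
Reagents that add atoms: none
Why: Lewis acid cleavage of aryl methyl ethers: boron binds each ether oxygen and bromide attacks the methyl group (SN2). At or below 0 °C the alkyl esters and the lactone should largely survive, and any ester cleaved early converges in step 9.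

Step 9
Reactants: 16 (1R,2S)-2-(ethoxycarbonyl)-6,7-dihydroxy-1-[6-(methoxycarbonyl)-2-oxo-2H-pyran-4-yl]-1,2-dihydronaphthalene-3-carboxylic acid
Product: 17 (1R,2S)-1-(6-carboxy-2-oxo-2H-pyran-4-yl)-6,7-dihydroxy-1,2-dihydronaphthalene-2,3-dicarboxylic acid
Conditions: 6 M HCl, 1,4-dioxane, 80 °C, argon
Reagents that add atoms: water, O
Why: Acid-catalysed ester hydrolysis (acyl–oxygen cleavage). Acid is used because hydroxide would open ring C and deprotonate C1 and C2. The pyranone acid is itself formed in hot hydrochloric acid (step 1), and the catechol is stable to acid when air is excluded.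

## Compound list

1 | methyl 3-methylbut-2-enoate | CC(C)=CC(=O)OC | starting material
2 | dimethyl oxalate | COC(=O)C(=O)OC | starting material
3 | potassium (2Z,4Z)-1,6-dimethoxy-4-methyl-1,6-dioxohexa-2,4-dien-2-olate (delocalised dienolate, drawn in the geometry that lactonises) | [K+].[O-]/C(=C\C(C)=C/C(=O)OC)C(=O)OC | intermediate
4 | 4-methyl-2-oxo-2H-pyran-6-carboxylic acid | Cc1cc(C(=O)O)oc(=O)c1 | intermediate
5 | methyl 4-methyl-2-oxo-2H-pyran-6-carboxylate | COC(=O)c1cc(C)cc(=O)o1 | intermediate
6 | methyl 4-(bromomethyl)-2-oxo-2H-pyran-6-carboxylate | COC(=O)c1cc(CBr)cc(=O)o1 | intermediate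
7 | (3,4-dimethoxyphenyl)boronic acid | COc1ccc(B(O)O)cc1OC | starting material
8 | methyl 4-(3,4-dimethoxybenzyl)-2-oxo-2H-pyran-6-carboxylate | COC(=O)c1cc(Cc2ccc(OC)c(OC)c2)cc(=O)o1 | intermediate
9 | ethyl (E)-4-oxobut-2-enoate | CCOC(=O)/C=C/C=O | starting material
10 | ethyl (2R,3S)-3-(3,4-dimethoxyphenyl)-3-[6-(methoxycarbonyl)-2-oxo-2H-pyran-4-yl]-2-(2-oxoethyl)propanoate (formed together with its C3 epimer) | COc1ccc(cc1OC)[C@@H](c1cc(C(=O)OC)oc(=O)c1)[C@@H](CC=O)C(=O)OCC | intermediate
11 | ethyl (1R,2R)-4-hydroxy-6,7-dimethoxy-1-[6-(methoxycarbonyl)-2-oxo-2H-pyran-4-yl]-1,2,3,4-tetrahydronaphthalene-2-carboxylate (both C4 epimers, which converge on dehydration) | C1C(O)c2cc(OC)c(OC)cc2[C@@H](c2cc(C(=O)OC)oc(=O)c2)[C@@H]1C(=O)OCC | intermediate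
12 | ethyl (1R,2R)-6,7-dimethoxy-1-[6-(methoxycarbonyl)-2-oxo-2H-pyran-4-yl]-1,2-dihydronaphthalene-2-carboxylate | C1=Cc2cc(OC)c(OC)cc2[C@@H](c2cc(C(=O)OC)oc(=O)c2)[C@@H]1C(=O)OCC | intermediate
13 | ethyl (1R,2S)-3-[(dimethyliminio)methyl]-6,7-dimethoxy-1-[6-(methoxycarbonyl)-2-oxo-2H-pyran-4-yl]-1,2-dihydronaphthalene-2-carboxylate chloride | C[N+](C)=CC1=Cc2cc(OC)c(OC)cc2[C@@H](c2cc(C(=O)OC)oc(=O)c2)[C@@H]1C(=O)OCC.[Cl-] | intermediate
14 | ethyl (1R,2S)-3-formyl-6,7-dimethoxy-1-[6-(methoxycarbonyl)-2-oxo-2H-pyran-4-yl]-1,2-dihydronaphthalene-2-carboxylate | O=CC1=Cc2cc(OC)c(OC)cc2[C@@H](c2cc(C(=O)OC)oc(=O)c2)[C@@H]1C(=O)OCC | intermediate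
15 | (1R,2S)-2-(ethoxycarbonyl)-6,7-dimethoxy-1-[6-(methoxycarbonyl)-2-oxo-2H-pyran-4-yl]-1,2-dihydronaphthalene-3-carboxylic acid | O=C(O)C1=Cc2cc(OC)c(OC)cc2[C@@H](c2cc(C(=O)OC)oc(=O)c2)[C@@H]1C(=O)OCC | intermediate
16 | (1R,2S)-2-(ethoxycarbonyl)-6,7-dihydroxy-1-[6-(methoxycarbonyl)-2-oxo-2H-pyran-4-yl]-1,2-dihydronaphthalene-3-carboxylic acid | O=C(O)C1=Cc2cc(O)c(O)cc2[C@@H](c2cc(C(=O)OC)oc(=O)c2)[C@@H]1C(=O)OCC | intermediate
17 | (1R,2S)-1-(6-carboxy-2-oxo-2H-pyran-4-yl)-6,7-dihydroxy-1,2-dihydronaphthalene-2,3-dicarboxylic acid | O=C(O)C1=Cc2cc(O)c(O)cc2[C@@H](c2cc(C(=O)O)oc(=O)c2)[C@@H]1C(=O)O | target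

## Step count and risk

Total step count: 9. Longest linear sequence: 9 steps (from 1 and 2 to 17); 7 and 9 enter as purchased partners.

**Step 5 (key step, proposed new method).**
- What may go wrong:
  - Deprotonation of 8 by a weak amine may be too slow to keep up with the iminium cycle. The uncatalysed, base-mediated addition to free 9 would then take over and erode enantioselectivity and regiochemistry.
  - The secondary amine catalyst may be consumed by conjugate attack on the electron-poor pyranone.
  - Equilibration at C1 may stop short of the trans isomer, or may begin to involve C2–H, with alkene migration.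
  - The electron-rich styrene may dimerise or disproportionate in the acid stage.
- Fallback (known chemistry): the fallback separates nucleophile generation from the catalytic cycle. From 8, soft enolisation with t-BuMe2SiOSO2CF3 and Et3N in CH2Cl2 at 0 °C should give the silyl dienol ether methyl 6-[(tert-butyldimethylsilyl)oxy]-4-[(3,4-dimethoxyphenyl)methylidene]-4H-pyran-2-carboxylate F1. An organocatalytic Mukaiyama–Michael addition of F1 to 9 follows, with the trifluoroacetate salt of (2S,5S)-5-benzyl-2-tert-butyl-3-methylimidazolidin-4-one (20 mol %) in wet CH2Cl2 at −40 °C. This is the established reaction type for silyloxy dienes and 4-oxobutenoates, and the catalyst exposes the same face of the β-carbon. With loss of the silanol it should deliver 10, where the sequence rejoins the route; 10 is cyclised and equilibrated as in the second and third stages of step 5 to give 12.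

**Step 6.**
- What may go wrong:
  - Attack at C3 may be slow because the neighbouring C2 ester hinders and deactivates it.
  - Formylation of ring A at C5 or C8 may compete at the temperature then required.
  - Acid-promoted disproportionation towards the naphthalene is possible.
- Fallback: from 12, Friedel–Crafts-type chlorocarbonylation of the styrene with oxalyl chloride (CH2Cl2, 0 °C to rt, with loss of carbon monoxide) should give the acid chloride ethyl (1R,2S)-3-(chlorocarbonyl)-6,7-dimethoxy-1-[6-(methoxycarbonyl)-2-oxo-2H-pyran-4-yl]-1,2-dihydronaphthalene-2-carboxylate F2. Quenching with water returns the sequence to the route at 15 and saves the oxidation step.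

**Step 4.**
- What may go wrong:
  - Aqueous base may open the lactone or hydrolyse the ester.
  - Deprotonated 8 may be alkylated by 6.
  - Coupling may occur at the allylic terminus C3' instead of the CH2 carbon.
- Fallback: a base-free Negishi coupling. Zinc insertion (Zn dust, LiCl, THF) into 4-iodo-1,2-dimethoxybenzene gives (3,4-dimethoxyphenyl)zinc iodide F3. This is coupled with 6 using Pd(PPh3)4 in THF at rt and returns to the route at 8.

**Step 9 (with step 8).**
- What may go wrong:
  - Hydrolysis of the hindered C2 ester may be slow.
  - Prolonged heating in acid may then cause epimerisation at C2, alkene migration or decarboxylation of the β,γ-unsaturated C2 acid.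
  - The free catechol may oxidise if air enters.
- Fallback: the order and the mechanism of deprotection are changed. From 15, both esters are cleaved under neutral conditions with Me3SnOH in 1,2-dichloroethane at 70 °C to give (1R,2S)-1-(6-carboxy-2-oxo-2H-pyran-4-yl)-6,7-dimethoxy-1,2-dihydronaphthalene-2,3-dicarboxylic acid F4. The ethers are then cleaved last with BBr3 in CH2Cl2 (−78 to 0 °C, then water), which arrives at 17 without heating the free catechol.

## Further compounds

F1 | step 5 | methyl 6-[(tert-butyldimethylsilyl)oxy]-4-[(3,4-dimethoxyphenyl)methylidene]-4H-pyran-2-carboxylate (exocyclic alkene geometry not controlled) | COC(=O)C1=CC(=Cc2ccc(OC)c(OC)c2)C=C(O[Si](C)(C)C(C)(C)C)O1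
F2 | step 6 | ethyl (1R,2S)-3-(chlorocarbonyl)-6,7-dimethoxy-1-[6-(methoxycarbonyl)-2-oxo-2H-pyran-4-yl]-1,2-dihydronaphthalene-2-carboxylate | O=C(Cl)C1=Cc2cc(OC)c(OC)cc2[C@@H](c2cc(C(=O)OC)oc(=O)c2)[C@@H]1C(=O)OCC
F3 | step 4 | (3,4-dimethoxyphenyl)zinc iodide | COc1ccc([Zn]I)cc1OC
F4 | step 9 | (1R,2S)-1-(6-carboxy-2-oxo-2H-pyran-4-yl)-6,7-dimethoxy-1,2-dihydronaphthalene-2,3-dicarboxylic acid | O=C(O)C1=Cc2cc(OC)c(OC)cc2[C@@H](c2cc(C(=O)O)oc(=O)c2)[C@@H]1C(=O)O
A1 | alternative 1 | (1R,2S)-6,7-dimethoxy-2,3-bis(methoxycarbonyl)-1,2-dihydronaphthalene-1-carboxylic acid (cis) | COC(=O)C1=Cc2cc(OC)c(OC)cc2[C@H](C(=O)O)[C@@H]1C(=O)OC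
A2 | alternative 2 | 1-tert-butyl 2,3-dimethyl (1S,2S)-6,7-dimethoxy-1,2-dihydronaphthalene-1,2,3-tricarboxylate (trans) | COC(=O)C1=Cc2cc(OC)c(OC)cc2[C@@H](C(=O)OC(C)(C)C)[C@@H]1C(=O)OC
A3 | alternative 3 | dimethyl (1R,2S)-1-[3,4-bis(benzyloxy)phenyl]-6,7-dimethoxy-1,2-dihydronaphthalene-2,3-dicarboxylate | COC(=O)C1=Cc2cc(OC)c(OC)cc2[C@@H](c2ccc(OCc3ccccc3)c(OCc3ccccc3)c2)[C@@H]1C(=O)OC
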